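**Retrosynthetic overview**
- Ring C (the pyranone) closes last, by acid cyclodehydration of an o-hydroxyaryl 1,3-diketone made by an intermolecular Claisen condensation of an aryl methyl ketone with methyl benzoate.
- The acetyl group enters by bromination and bromine–lithium exchange on a 2-arylpiperidine whose two free ring positions are equivalent, so the 5-OMe/7-OH/8-piperidinyl pattern is fixed by symmetry.
- The piperidine ring is formed before ring C: lactam reduction, from lactamisation of a δ-amino ester, from Wittig homologation of a β-amino aldehyde.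
- Key C–C bond and the only stereocentre: Mannich addition of the titanium enolate of methyl acetate to the (S)-N-tert-butanesulfinyl imine of 4-methoxy-2,6-bis(methoxymethoxy)benzaldehyde.
- That aldehyde comes from 5-methoxyresorcinol by MOM protection and directed ortho-lithiation/formylation; ring A is present from the start.

Assumption: the stereocentre read from the SMILES is (R) at C-2 of the piperidine, and the target is isolated as the neutral free base.

**Route**

Step 1
Reactants: 1 5-methoxybenzene-1,3-diol (5-methoxyresorcinol); 2 chloromethyl methyl ether (MOMCl)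
Product: 3 1-methoxy-3,5-bis(methoxymethoxy)benzene
Conditions: MOMCl (2.6 equiv), i-Pr2NEt (3 equiv), CH2Cl2, 0 °C → rt
Reagents that add atoms: chloromethyl methyl ether, COCCl
Why: Williamson-type O-alkylation of both phenols gives the bis-MOM acetal, which later directs lithiation and survives the basic, hydride and organometallic steps.

Step 2
Reactants: 3 1-methoxy-3,5-bis(methoxymethoxy)benzene; 4 N,N-dimethylformamide
Product: 6 4-methoxy-2,6-bis(methoxymethoxy)benzaldehyde, via aryllithium 5 (not isolated)
Conditions: n-BuLi, TMEDA, THF, 0 °C, 1 h; then DMF, 0 °C → rt; H2O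
Reagents that add atoms: N,N-dimethylformamide, CN(C)C=O
Why: Directed ortho-metalation takes place at the doubly chelation-activated position between the two OMOM groups, and formylation of the aryllithium with DMF puts the aldehyde para to OMe.

Step 3
Reactants: 6 4-methoxy-2,6-bis(methoxymethoxy)benzaldehyde; 7 (S)-2-methylpropane-2-sulfinamide
Product: 8 (S)-N-{(E)-[4-methoxy-2,6-bis(methoxymethoxy)phenyl]methylidene}-2-methylpropane-2-sulfinamide
Conditions: Ti(OEt)4 (3 equiv), THF, 65 °C
Reagents that add atoms: (S)-2-methylpropane-2-sulfinamide, CC(C)(C)[S@](=O)N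
Why: Ellman imine condensation, in which Ti(OEt)4 acts as Lewis acid and water scavenger, gives the E-configured N-sulfinyl aldimine even from a hindered aldehyde and leaves the MOM acetals intact.

Step 4
Reactants: 8 (S)-N-{(E)-[4-methoxy-2,6-bis(methoxymethoxy)phenyl]methylidene}-2-methylpropane-2-sulfinamide; 9 methyl acetate
Product: 12 methyl (3R)-3-{[(S)-tert-butylsulfinyl]amino}-3-[4-methoxy-2,6-bis(methoxymethoxy)phenyl]propanoate, via lithium enolate of methyl acetate 10 (not isolated), via titanium enolate of methyl acetate 11 (not isolated)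
Conditions: LiN(i-Pr)2, THF, −78 °C; ClTi(O-i-Pr)3, −78 °C; then 8, −78 °C, 4 h; H2O
Reagents that add atoms: methyl acetate, COC(C)=O
Why: Mannich-type addition of the titanium ester enolate through a closed chair-like Zimmerman–Traxler transition state chelated by the sulfinyl imine delivers the enolate to the Re face of the (S)-sulfinyl imine, which sets the (3R) stereocentre, and the minor diastereomer is removed by chromatography.

Step 5
Reactants: 12 methyl (3R)-3-{[(S)-tert-butylsulfinyl]amino}-3-[4-methoxy-2,6-bis(methoxymethoxy)phenyl]propanoate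
Product: 13 (3R)-3-{[(S)-tert-butylsulfinyl]amino}-3-[4-methoxy-2,6-bis(methoxymethoxy)phenyl]propanal
Conditions: i-Bu2AlH (2.5 equiv), CH2Cl2, −78 °C; aq. potassium sodium tartrate work-up
Reagents that add atoms: none
Why: Partial hydride reduction of the ester stops at the aldehyde because the aluminium hemiacetal, chelated by the deprotonated sulfinamide, is stable at −78 °C and collapses only on work-up.

Step 6
Reactants: 13 (3R)-3-{[(S)-tert-butylsulfinyl]amino}-3-[4-methoxy-2,6-bis(methoxymethoxy)phenyl]propanal; 14 methyl (triphenylphosphoranylidene)acetate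
Product: 15 methyl (2E,5R)-5-{[(S)-tert-butylsulfinyl]amino}-5-[4-methoxy-2,6-bis(methoxymethoxy)phenyl]pent-2-enoate
Conditions: Ph3P=CHCO2Me, CH2Cl2, rt (crude aldehyde used at once)
Reagents that add atoms: methyl (triphenylphosphoranylidene)acetate, COC(=O)C=P(c1ccccc1)(c1ccccc1)c1ccccc1
Why: Wittig olefination with a stabilised ylide is E-selective and neutral, so the β-sulfinamido aldehyde does not eliminate and the stereocentre is untouched.

Step 7
Reactants: 15 methyl (2E,5R)-5-{[(S)-tert-butylsulfinyl]amino}-5-[4-methoxy-2,6-bis(methoxymethoxy)phenyl]pent-2-enoate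
Product: 16 methyl (5R)-5-{[(S)-tert-butylsulfinyl]amino}-5-[4-methoxy-2,6-bis(methoxymethoxy)phenyl]pentanoate
Conditions: H2 (1 atm), 10% Pd/C, EtOAc, rt
Reagents that add atoms: none
Why: Heterogeneous catalytic hydrogenation saturates the conjugated alkene, while the sulfinamide, the MOM ethers and the benzylic C–N bond are inert at 1 atm and room temperature.

Step 8
Reactants: 16 methyl (5R)-5-{[(S)-tert-butylsulfinyl]amino}-5-[4-methoxy-2,6-bis(methoxymethoxy)phenyl]pentanoate
Product: 18 (6R)-6-[4-methoxy-2,6-bis(methoxymethoxy)phenyl]piperidin-2-one, via amino ester hydrochloride 17 (not isolated)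
Conditions: HCl (4 M in dioxane, 2 equiv), MeOH, 0 °C, 30 min; then Et3N, MeOH, 60 °C
Reagents that add atoms: none
Why: Acidolysis of the N–S bond with a stoichiometric amount of HCl at 0 °C is much faster than MOM acetal cleavage, and the freed δ-amino ester closes to the six-membered lactam by intramolecular aminolysis without touching the stereocentre.

Step 9
Reactants: 18 (6R)-6-[4-methoxy-2,6-bis(methoxymethoxy)phenyl]piperidin-2-one
Product: 19 (2R)-2-[4-methoxy-2,6-bis(methoxymethoxy)phenyl]piperidine
Conditions: LiAlH4 (3 equiv), THF, 66 °C; then H2O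
Reagents that add atoms: none
Why: Hydride reduction of the secondary lactam gives the piperidine, and the MOM ethers and the stereocentre are inert to LiAlH4.

Step 10
Reactants: 19 (2R)-2-[4-methoxy-2,6-bis(methoxymethoxy)phenyl]piperidine; 20 di-tert-butyl dicarbonate
Product: 21 tert-butyl (2R)-2-[4-methoxy-2,6-bis(methoxymethoxy)phenyl]piperidine-1-carboxylate
Conditions: Boc2O (1.5 equiv), Et3N, THF, 50 °C
Reagents that add atoms: di-tert-butyl dicarbonate, CC(C)(C)OC(=O)OC(=O)OC(C)(C)C
Why: N-acylation to the Boc carbamate masks the amine against the organolithium and Claisen steps and is removed by the same acid as the MOM groups.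

Step 11
Reactants: 21 tert-butyl (2R)-2-[4-methoxy-2,6-bis(methoxymethoxy)phenyl]piperidine-1-carboxylate; 22 N-bromosuccinimide
Product: 23 tert-butyl (2R)-2-[3-bromo-4-methoxy-2,6-bis(methoxymethoxy)phenyl]piperidine-1-carboxylate
Conditions: NBS (1.0 equiv), MeCN, −20 → 0 °C, dark
Reagents that add atoms: N-bromosuccinimide, O=C1CCC(=O)N1Br
Why: Electrophilic aromatic bromination of the trialkoxy arene is fast under neutral conditions, the two free positions are equivalent so only one regioisomer can form, and one equivalent at low temperature stops at the monobromide.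

Step 12
Reactants: 23 tert-butyl (2R)-2-[3-bromo-4-methoxy-2,6-bis(methoxymethoxy)phenyl]piperidine-1-carboxylate; 24 N-methoxy-N-methylacetamide
Product: 26 tert-butyl (2R)-2-[3-acetyl-4-methoxy-2,6-bis(methoxymethoxy)phenyl]piperidine-1-carboxylate, via aryllithium 25 (not isolated)
Conditions: n-BuLi (1.1 equiv), THF, −78 °C, 15 min; then MeC(O)N(OMe)Me, −78 → 0 °C; H2O
Reagents that add atoms: N-methoxy-N-methylacetamide, CON(C)C(C)=O
Why: Bromine–lithium exchange at −78 °C is faster than attack on the Boc group or benzylic deprotonation, and Weinreb ketone synthesis stops at the methyl ketone through the chelated tetrahedral intermediate.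

Step 13
Reactants: 26 tert-butyl (2R)-2-[3-acetyl-4-methoxy-2,6-bis(methoxymethoxy)phenyl]piperidine-1-carboxylate; 27 methyl benzoate
Product: 28 tert-butyl (2R)-2-[4-methoxy-2,6-bis(methoxymethoxy)-3-(3-oxo-3-phenylpropanoyl)phenyl]piperidine-1-carboxylate
Conditions: NaH (4 equiv), PhCO2Me (3 equiv), THF, 65 °C; then AcOH, 0 °C
Reagents that add atoms: methyl benzoate, COC(=O)c1ccccc1
Why: Intermolecular crossed Claisen condensation of the methyl ketone enolate with a non-enolisable ester is driven to completion by deprotonation of the 1,3-diketone, and the Boc carbamate and the benzylic stereocentre are not affected by NaH.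

Step 14
Reactants: 28 tert-butyl (2R)-2-[4-methoxy-2,6-bis(methoxymethoxy)-3-(3-oxo-3-phenylpropanoyl)phenyl]piperidine-1-carboxylate
Product: 30 7-hydroxy-5-methoxy-2-phenyl-8-[(2R)-piperidin-2-yl]-4H-chromen-4-one, via deprotected diketone hydrochloride 29 (not isolated)
Conditions: HCl (3 M in MeOH), rt, 12 h, then 50 °C, 3 h; then aq. NaHCO3 to pH 8
Reagents that add atoms: none
Why: Acidolysis removes both MOM acetals and the Boc group, and acid-catalysed cyclodehydration of the 2-hydroxyaryl 1,3-diketone (the flavone closure of the Baker–Venkataraman sequence) can only involve the hydroxyl ortho to the acyl group, so ring C forms with the piperidine at C-8 and the stereocentre, held as its ammonium salt, is not touched.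

**Compound list**

1 | 5-methoxybenzene-1,3-diol (5-methoxyresorcinol) | COc1cc(O)cc(O)c1 | starting material
2 | chloromethyl methyl ether | COCCl | starting material
3 | 1-methoxy-3,5-bis(methoxymethoxy)benzene | COCOc1cc(OC)cc(OCOC)c1 | intermediate
4 | N,N-dimethylformamide | CN(C)C=O | starting material
5 | [4-methoxy-2,6-bis(methoxymethoxy)phenyl]lithium (formed in the flask) | [Li]c1c(OCOC)cc(OC)cc1OCOC | intermediate
6 | 4-methoxy-2,6-bis(methoxymethoxy)benzaldehyde | COCOc1cc(OC)cc(OCOC)c1C=O | intermediate
7 | (S)-2-methylpropane-2-sulfinamide | CC(C)(C)[S@](=O)N | starting material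
8 | (S)-N-{(E)-[4-methoxy-2,6-bis(methoxymethoxy)phenyl]methylidene}-2-methylpropane-2-sulfinamide | COCOc1cc(OC)cc(OCOC)c1/C=N/[S@@](=O)C(C)(C)C | intermediate
9 | methyl acetate | COC(C)=O | starting material
10 | lithium enolate of methyl acetate (formed in the flask) | C=C(OC)O[Li] | intermediate
11 | triisopropoxytitanium enolate of methyl acetate (formed in the flask) | C=C(OC)O[Ti](OC(C)C)(OC(C)C)OC(C)C | intermediate
12 | methyl (3R)-3-{[(S)-tert-butylsulfinyl]amino}-3-[4-methoxy-2,6-bis(methoxymethoxy)phenyl]propanoate | COC(=O)C[C@@H](N[S@@](=O)C(C)(C)C)c1c(OCOC)cc(OC)cc1OCOC | intermediate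
13 | (3R)-3-{[(S)-tert-butylsulfinyl]amino}-3-[4-methoxy-2,6-bis(methoxymethoxy)phenyl]propanal | O=CC[C@@H](N[S@@](=O)C(C)(C)C)c1c(OCOC)cc(OC)cc1OCOC | intermediate
14 | methyl (triphenylphosphoranylidene)acetate | COC(=O)C=P(c1ccccc1)(c1ccccc1)c1ccccc1 | starting material
15 | methyl (2E,5R)-5-{[(S)-tert-butylsulfinyl]amino}-5-[4-methoxy-2,6-bis(methoxymethoxy)phenyl]pent-2-enoate | COC(=O)/C=C/C[C@@H](N[S@@](=O)C(C)(C)C)c1c(OCOC)cc(OC)cc1OCOC | intermediate
16 | methyl (5R)-5-{[(S)-tert-butylsulfinyl]amino}-5-[4-methoxy-2,6-bis(methoxymethoxy)phenyl]pentanoate | COC(=O)CCC[C@@H](N[S@@](=O)C(C)(C)C)c1c(OCOC)cc(OC)cc1OCOC | intermediate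
17 | methyl (5R)-5-amino-5-[4-methoxy-2,6-bis(methoxymethoxy)phenyl]pentanoate hydrochloride (formed in the flask) | COC(=O)CCC[C@@H](N)c1c(OCOC)cc(OC)cc1OCOC.Cl | intermediate
18 | (6R)-6-[4-methoxy-2,6-bis(methoxymethoxy)phenyl]piperidin-2-one | O=C1CCC[C@@H](N1)c2c(OCOC)cc(OC)cc2OCOC | intermediate
19 | (2R)-2-[4-methoxy-2,6-bis(methoxymethoxy)phenyl]piperidine | COCOc1cc(OC)cc(OCOC)c1[C@H]2CCCCN2 | intermediate
20 | di-tert-butyl dicarbonate | CC(C)(C)OC(=O)OC(=O)OC(C)(C)C | starting material
21 | tert-butyl (2R)-2-[4-methoxy-2,6-bis(methoxymethoxy)phenyl]piperidine-1-carboxylate | COCOc1cc(OC)cc(OCOC)c1[C@H]2CCCCN2C(=O)OC(C)(C)C | intermediate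
22 | N-bromosuccinimide | O=C1CCC(=O)N1Br | starting material
23 | tert-butyl (2R)-2-[3-bromo-4-methoxy-2,6-bis(methoxymethoxy)phenyl]piperidine-1-carboxylate | COCOc1cc(OC)c(Br)c(OCOC)c1[C@H]2CCCCN2C(=O)OC(C)(C)C | intermediate
24 | N-methoxy-N-methylacetamide | CON(C)C(C)=O | starting material
25 | aryllithium from 23: tert-butyl (2R)-2-[3-lithio-4-methoxy-2,6-bis(methoxymethoxy)phenyl]piperidine-1-carboxylate (formed in the flask) | COCOc1cc(OC)c([Li])c(OCOC)c1[C@H]2CCCCN2C(=O)OC(C)(C)C | intermediate
26 | tert-butyl (2R)-2-[3-acetyl-4-methoxy-2,6-bis(methoxymethoxy)phenyl]piperidine-1-carboxylate | COCOc1cc(OC)c(C(C)=O)c(OCOC)c1[C@H]2CCCCN2C(=O)OC(C)(C)C | intermediate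
27 | methyl benzoate | COC(=O)c1ccccc1 | starting material
28 | tert-butyl (2R)-2-[4-methoxy-2,6-bis(methoxymethoxy)-3-(3-oxo-3-phenylpropanoyl)phenyl]piperidine-1-carboxylate | COCOc1cc(OC)c(C(=O)CC(=O)c3ccccc3)c(OCOC)c1[C@H]2CCCCN2C(=O)OC(C)(C)C | intermediate
29 | 1-{2,4-dihydroxy-6-methoxy-3-[(2R)-piperidin-2-yl]phenyl}-3-phenylpropane-1,3-dione hydrochloride (formed in the flask) | COc1cc(O)c([C@H]2CCCCN2)c(O)c1C(=O)CC(=O)c3ccccc3.Cl | intermediate
30 | 7-hydroxy-5-methoxy-2-phenyl-8-[(2R)-piperidin-2-yl]-4H-chromen-4-one | COc1cc(O)c([C@H]2CCCCN2)c2oc(-c3ccccc3)cc(=O)c12 | target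

**Totals and weak points**

Total step count: 14. Longest linear sequence: 14 steps (fully linear, from 1 to 30).

Three steps most likely to fail:

Step 4. The aldimine is di-ortho-substituted and electron-rich, so the Mannich addition may be slow or less diastereoselective than usual. The ortho-alkoxy groups could also perturb the facial sense, so the configuration and ee should be confirmed by chiral HPLC at 19 or 21. The fallback sets out from 8 and comes back at 19. Allylmagnesium bromide in CH2Cl2 at −78 °C (chelate-controlled Grignard addition, same facial sense) gives (S)-N-{(1R)-1-[4-methoxy-2,6-bis(methoxymethoxy)phenyl]but-3-en-1-yl}-2-methylpropane-2-sulfinamide F1. N-allylation (NaH, allyl bromide, DMF) gives (S)-N-{(1R)-1-[4-methoxy-2,6-bis(methoxymethoxy)phenyl]but-3-en-1-yl}-2-methyl-N-(prop-2-en-1-yl)propane-2-sulfinamide F2. Ring-closing metathesis with the second-generation Grubbs catalyst (CH2Cl2, 40 °C) gives (2R)-1-[(S)-tert-butylsulfinyl]-2-[4-methoxy-2,6-bis(methoxymethoxy)phenyl]-1,2,3,6-tetrahydropyridine F3. Hydrogenation (H2, Pd/C, EtOAc) gives (2R)-1-[(S)-tert-butylsulfinyl]-2-[4-methoxy-2,6-bis(methoxymethoxy)phenyl]piperidine F4. HCl (2 equiv, dioxane/MeOH, 0 °C) followed by aq. NaHCO3 then removes the sulfinyl group and gives 19.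

Step 8. Cleaving the N-sulfinyl group without losing an aryl MOM ether depends on acid stoichiometry and temperature, and a partly deprotected mixture would lower the yield. The fallback sets out from 16 and comes back at 18. Excess HCl in MeOH at rt deliberately removes the sulfinyl group and both MOM groups to give methyl (5R)-5-amino-5-(2,6-dihydroxy-4-methoxyphenyl)pentanoate hydrochloride F5. Et3N in MeOH at 60 °C lactamises it to (6R)-6-(2,6-dihydroxy-4-methoxyphenyl)piperidin-2-one F6. Both phenols are then re-protected with MOMCl and i-Pr2NEt in CH2Cl2 (the lactam N–H does not react), which gives 18.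

Step 12. The hindered aryllithium may deprotonate the enolisable Weinreb amide instead of adding to it, which returns the debrominated arene 21, or may attack the Boc group on warming. The fallback sets out from 23 and comes back at 26. Stille coupling with tributyl(1-ethoxyvinyl)stannane and Pd(PPh3)4 in toluene at 100 °C gives tert-butyl (2R)-2-[3-(1-ethoxyethenyl)-4-methoxy-2,6-bis(methoxymethoxy)phenyl]piperidine-1-carboxylate F7. Brief hydrolysis of the enol ether with 0.5 M aqueous HCl in THF at 0 °C, which spares the MOM and Boc groups, gives 26.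

**Further compounds**

F1 | step 4 | (S)-N-{(1R)-1-[4-methoxy-2,6-bis(methoxymethoxy)phenyl]but-3-en-1-yl}-2-methylpropane-2-sulfinamide | C=CC[C@@H](N[S@@](=O)C(C)(C)C)c1c(OCOC)cc(OC)cc1OCOC
F2 | step 4 | (S)-N-{(1R)-1-[4-methoxy-2,6-bis(methoxymethoxy)phenyl]but-3-en-1-yl}-2-methyl-N-(prop-2-en-1-yl)propane-2-sulfinamide | C=CC[C@@H](N(CC=C)[S@@](=O)C(C)(C)C)c1c(OCOC)cc(OC)cc1OCOC
F3 | step 4 | (2R)-1-[(S)-tert-butylsulfinyl]-2-[4-methoxy-2,6-bis(methoxymethoxy)phenyl]-1,2,3,6-tetrahydropyridine | CC(C)(C)[S@](=O)N1CC=CC[C@@H]1c2c(OCOC)cc(OC)cc2OCOC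
F4 | step 4 | (2R)-1-[(S)-tert-butylsulfinyl]-2-[4-methoxy-2,6-bis(methoxymethoxy)phenyl]piperidine | CC(C)(C)[S@](=O)N1CCCC[C@@H]1c2c(OCOC)cc(OC)cc2OCOC
F5 | step 8 | methyl (5R)-5-amino-5-(2,6-dihydroxy-4-methoxyphenyl)pentanoate hydrochloride | COC(=O)CCC[C@@H](N)c1c(O)cc(OC)cc1O.Cl
F6 | step 8 | (6R)-6-(2,6-dihydroxy-4-methoxyphenyl)piperidin-2-one | O=C1CCC[C@@H](N1)c2c(O)cc(OC)cc2O
F7 | step 12 | tert-butyl (2R)-2-[3-(1-ethoxyethenyl)-4-methoxy-2,6-bis(methoxymethoxy)phenyl]piperidine-1-carboxylate | CCOC(=C)c1c(OC)cc(OCOC)c([C@H]2CCCCN2C(=O)OC(C)(C)C)c1OCOC
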